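**Plan**

- Retrosynthesis: the five aryl O–Si bonds are cut first. Both ketones are then taken back to carbinols and cut at carbinol C–vinyl C (C7 side chain), at C7–CHO and at carbinol C–aryl C (C3 side chain). The C7–I bond follows, then the C2–C3 bond of the dihydrofuran, and last the aryl–C(diazo) bond, the aryl–I bond and the benzyl ether C–O bond of a phloroglucinol triether.
- Enabling feature: C2 is a benzylic C–H carbon bound to O1 and stands 1,5 to C3. A carbenoid centred on C3 (attached to C3a of ring A) can therefore reach a C–H bond of a 4-silyloxybenzyl ether on the C7a oxygen.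
- Forward: ring A from phloroglucinol is etherified, iodinated and coupled with ethyl diazoacetate. The dihydrofuran, the only ring that is built, closes by C2–C3 formation. Then come C7 iodination, ester → aldehyde → aryl carbinol at C3, iodide → aldehyde → allylic carbinol at C7, oxidation of both carbinols and desilylation.
- Stereochemistry: C2 comes from selection of one enantiotopic benzylic hydrogen by the chiral dirhodium carboxylate. C3 is set by base equilibration to the thermodynamic trans isomer. The two carbinol centres are transient and are erased by oxidation.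

Key step: step 6

**Remarks on the chemistry**

- TIPS = triisopropylsilyl, Si(i-Pr)3; TIPSO = triisopropylsilyloxy. All six phenols are carried as TIPS ethers.
- Rh2(S-PTTL)4 = dirhodium tetrakis[N-phthaloyl-(S)-tert-leucinate]. It is assumed to select the benzylic hydrogen that leads to 2R, as expected for ortho-benzyloxy aryldiazoacetates. If this hindered substrate responds with the opposite sense, Rh2(R-PTTL)4 is used with everything else unchanged.
- The Cahn–Ingold–Prelog descriptor at C3 reads R while C3 carries an ester, aldehyde or ketone carbon and S while it carries the free carbinol carbon. The spatial arrangement (trans to the C2 aryl group) is the same throughout.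

**Route**

Step 1
Reactants: 1 phloroglucinol
Product: 2 3,5-bis(TIPSO)phenol
Conditions: TIPSCl (2.0 equiv), imidazole, DMF, 0 °C → rt
Reagents that add atoms: triisopropylsilyl chloride, CC(C)[Si](Cl)(C(C)C)C(C)C
Why: Imidazole-mediated O-silylation of a phenol; with two equivalents of the bulky chloride the bis-ether should predominate and is separated from mono- and tris-ether, which can be recycled.

Step 2
Reactants: 3 4-hydroxybenzyl alcohol
Product: 5 4-(TIPSO)benzyl alcohol, via sodium phenoxide 4 (not isolated)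
Conditions: NaH (1.0 equiv), THF, 0 °C; TIPSCl (1.0 equiv), 0 °C → rt
Reagents that add atoms: triisopropylsilyl chloride, CC(C)[Si](Cl)(C(C)C)C(C)C
Why: Chemoselective O-silylation, since one equivalent of NaH deprotonates only the far more acidic phenol and the phenoxide 4 is silylated much faster than the neutral primary alcohol.

Step 3
Reactants: 2 3,5-bis(TIPSO)phenol; 5 4-(TIPSO)benzyl alcohol
Product: 6 1-[4-(TIPSO)benzyloxy]-3,5-bis(TIPSO)benzene
Conditions: PPh3, DIAD, THF, 0 °C → rt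
Reagents that add atoms: none
Why: Mitsunobu etherification of an acidic phenol with a primary benzylic alcohol under neutral conditions, which spares the aryl silyl ethers and avoids a labile 4-silyloxybenzyl halide.

Step 4
Reactants: 6 1-[4-(TIPSO)benzyloxy]-3,5-bis(TIPSO)benzene
Product: 7 2-iodo-1-[4-(TIPSO)benzyloxy]-3,5-bis(TIPSO)benzene
Conditions: NIS (1.0 equiv), CH2Cl2, −20 → 0 °C, dark
Reagents that add atoms: N-iodosuccinimide, O=C1CCC(=O)N1I
Why: Electrophilic aromatic iodination of the trioxygenated ring, by far the most activated arene; the two equivalent positions between the benzyloxy and a silyloxy group are less shielded than the position between the two TIPSO groups, and one equivalent of NIS at low temperature should stop at the mono-iodide.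

Step 5
Reactants: 7 2-iodo-1-[4-(TIPSO)benzyloxy]-3,5-bis(TIPSO)benzene; 8 ethyl diazoacetate
Product: 9 ethyl 2-diazo-2-{2-[4-(TIPSO)benzyloxy]-4,6-bis(TIPSO)phenyl}acetate
Conditions: Pd(PPh3)4 (5 mol %), Ag2CO3 (0.5 equiv), Et3N, toluene, rt
Reagents that add atoms: none
Why: Palladium-catalysed cross-coupling of an aryl iodide with an acceptor diazo compound with retention of the diazo group, by oxidative addition of zerovalent palladium, base-assisted palladation of ethyl diazoacetate at carbon (Ag2CO3 takes up iodide) and reductive elimination at room temperature, where the diazo ester survives.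

Step 6
Reactants: 9 ethyl 2-diazo-2-{2-[4-(TIPSO)benzyloxy]-4,6-bis(TIPSO)phenyl}acetate
Product: 11 ethyl (2R,3R)-4,6-bis(TIPSO)-2-[4-(TIPSO)phenyl]-2,3-dihydrobenzofuran-3-carboxylate, via cis ester 10 (not isolated)
Conditions: Rh2(S-PTTL)4 (2 mol %), toluene, −60 → −40 °C; then DBU (0.3 equiv), rt, same flask
Reagents that add atoms: none
Why: The dirhodium carboxylate decomposes the diazo ester with loss of N2 to a donor/acceptor rhodium carbenoid centred on the future C3, which inserts into one benzylic C–H bond of the ortho 4-silyloxybenzyl ether through a concerted, asynchronous three-centre transition state with hydride-transfer character and so forms C2–C3. The closest known reaction type is the intramolecular 1,5 C–H insertion of ortho-benzyloxy aryldiazoacetates under chiral dirhodium carboxylates, which gives cis-2-aryl-2,3-dihydrobenzofuran-3-carboxylates. The dihydrofuran closes as a five-membered ring by C–C bond formation between the carbenoid carbon and the ether carbon five atoms away (1,5-insertion). C2 is controlled by the chiral carboxylate ligands, which select one of the two enantiotopic benzylic hydrogens, whereas C3 arises cis under kinetic control (10) and is then equilibrated by DBU through the ester enolate to the trans isomer 11, in which aryl and ester groups avoid each other; C2 is not touched, because ring opening of that enolate would be a stereoelectronically disfavoured 5-endo-trig retro-oxa-Michael process. The step needs site selectivity, which is secured by the single oxygen-activated benzylic methylene ortho to the carbenoid, further activated by its para silyloxy group, while the C–H bonds of the silyl ethers are unactivated, hindered and would need a larger ring.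

Step 7
Reactants: 11 ethyl (2R,3R)-4,6-bis(TIPSO)-2-[4-(TIPSO)phenyl]-2,3-dihydrobenzofuran-3-carboxylate
Product: 12 ethyl (2R,3R)-7-iodo-4,6-bis(TIPSO)-2-[4-(TIPSO)phenyl]-2,3-dihydrobenzofuran-3-carboxylate
Conditions: NIS (1.05 equiv), MeCN/CH2Cl2, 0 °C → rt, dark
Reagents that add atoms: N-iodosuccinimide, O=C1CCC(=O)N1I
Why: Electrophilic aromatic iodination in which C7, flanked by the ring oxygen O1 and one silyloxy group, is more accessible than C5 between two TIPSO groups, in line with the preference for the position next to the ring oxygen in halogenation of 5,7-dioxygenated flavans, while the mono-oxygenated C2 aryl ring is far less reactive.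

Step 8
Reactants: 12 ethyl (2R,3R)-7-iodo-4,6-bis(TIPSO)-2-[4-(TIPSO)phenyl]-2,3-dihydrobenzofuran-3-carboxylate
Product: 14 (2R,3R)-7-iodo-4,6-bis(TIPSO)-2-[4-(TIPSO)phenyl]-2,3-dihydrobenzofuran-3-carbaldehyde, via aluminium hemiacetal 13 (not isolated)
Conditions: i-Bu2AlH (1.1 equiv), CH2Cl2, −78 °C; MeOH, aq. potassium sodium tartrate
Reagents that add atoms: none
Why: Partial reduction of an ester with i-Bu2AlH at −78 °C, which rests at the tetrahedral aluminium hemiacetal 13 until work-up; aryl iodide and silyl ethers are inert, and trans is the thermodynamic arrangement at C2/C3, so enolisation of the aldehyde should not erode it.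

Step 9
Reactants: 15 4-bromoresorcinol
Product: 16 1-bromo-2,4-bis(TIPSO)benzene
Conditions: TIPSCl (2.2 equiv), imidazole, DMF, rt
Reagents that add atoms: triisopropylsilyl chloride, CC(C)[Si](Cl)(C(C)C)C(C)C
Why: Standard imidazole-mediated silylation of both phenols.

Step 10
Reactants: 14 (2R,3R)-7-iodo-4,6-bis(TIPSO)-2-[4-(TIPSO)phenyl]-2,3-dihydrobenzofuran-3-carbaldehyde; 16 1-bromo-2,4-bis(TIPSO)benzene
Product: 18 [2,4-bis(TIPSO)phenyl]{(2R,3S)-7-iodo-4,6-bis(TIPSO)-2-[4-(TIPSO)phenyl]-2,3-dihydrobenzofuran-3-yl}methanol (both carbinol epimers), via aryl Grignard reagent 17 (not isolated)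
Conditions: 16, Mg, LiCl, THF, rt; then 14, THF, −78 → −40 °C; aq. NH4Cl
Reagents that add atoms: none
Why: Magnesium insertion gives the aryl Grignard reagent 17, used instead of the aryllithium because an ortho-silyloxy aryllithium is prone to 1,3 O-to-C silyl migration, and its 1,2-addition to the aldehyde is much faster than any reaction at the hindered aryl iodide; the new carbinol centre forms as a mixture that is removed in step 15.

Step 11
Reactants: 18 [2,4-bis(TIPSO)phenyl]{(2R,3S)-7-iodo-4,6-bis(TIPSO)-2-[4-(TIPSO)phenyl]-2,3-dihydrobenzofuran-3-yl}methanol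
Product: 21 (2R,3S)-3-{[2,4-bis(TIPSO)phenyl](hydroxy)methyl}-4,6-bis(TIPSO)-2-[4-(TIPSO)phenyl]-2,3-dihydrobenzofuran-7-carbaldehyde (both carbinol epimers), via arylmagnesium alkoxide 19 (not isolated), via magnesium hemiaminal 20 (not isolated)
Conditions: iPrMgCl·LiCl (2.5 equiv), THF, 0 °C → rt; DMF, 0 °C → rt; aq. NH4Cl
Reagents that add atoms: N,N-dimethylformamide, CN(C)C=O
Why: After the first equivalent of iPrMgCl·LiCl has deprotonated the hydroxyl group, iodine–magnesium exchange at C7, favoured by the two flanking oxygens, gives 19, and formylation with DMF (Bouveault aldehyde synthesis) gives 21 on hydrolysis of hemiaminal 20; no electrophilic or C–H acidic group is present at this stage.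

Step 12
Reactants: 22 4'-hydroxyacetophenone
Product: 23 4'-(TIPSO)acetophenone
Conditions: TIPSCl, imidazole, DMF, rt
Reagents that add atoms: triisopropylsilyl chloride, CC(C)[Si](Cl)(C(C)C)C(C)C
Why: Standard imidazole-mediated silylation of a phenol.

Step 13
Reactants: 23 4'-(TIPSO)acetophenone
Product: 24 N'-{1-[4-(TIPSO)phenyl]ethylidene}-2,4,6-triisopropylbenzenesulfonohydrazide
Conditions: 2,4,6-(i-Pr)3C6H2SO2NHNH2, THF, cat. AcOH, rt
Reagents that add atoms: 2,4,6-triisopropylbenzenesulfonyl hydrazide, NNS(=O)(=O)c1c(C(C)C)cc(C(C)C)cc1C(C)C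
Why: Condensation of a ketone with an arenesulfonyl hydrazide to the hydrazone needed for the Shapiro reaction.

Step 14
Reactants: 21 (2R,3S)-3-{[2,4-bis(TIPSO)phenyl](hydroxy)methyl}-4,6-bis(TIPSO)-2-[4-(TIPSO)phenyl]-2,3-dihydrobenzofuran-7-carbaldehyde; 24 N'-{1-[4-(TIPSO)phenyl]ethylidene}-2,4,6-triisopropylbenzenesulfonohydrazide
Product: 27 1-{(2R,3S)-3-{[2,4-bis(TIPSO)phenyl](hydroxy)methyl}-4,6-bis(TIPSO)-2-[4-(TIPSO)phenyl]-2,3-dihydrobenzofuran-7-yl}-2-[4-(TIPSO)phenyl]prop-2-en-1-ol (mixture of carbinol epimers), via dilithiated hydrazone 25 (not isolated), via vinyllithium 26 (not isolated)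
Conditions: 24 (3 equiv), n-BuLi (6 equiv), THF, −78 → 0 °C; then 21, −78 °C; aq. NH4Cl
Reagents that add atoms: none
Why: Shapiro reaction, in which double deprotonation at N–H and at the methyl group (the only α-position) gives 25, loss of sulfinate and N2 on warming gives the α-aryl vinyllithium 26, and 1,2-addition to the non-enolisable aldehyde installs the whole C7 side chain, one equivalent of 26 being spent on the free hydroxyl group; the new carbinol centre forms as a mixture that is removed in step 15.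

Step 15
Reactants: 27 1-{(2R,3S)-3-{[2,4-bis(TIPSO)phenyl](hydroxy)methyl}-4,6-bis(TIPSO)-2-[4-(TIPSO)phenyl]-2,3-dihydrobenzofuran-7-yl}-2-[4-(TIPSO)phenyl]prop-2-en-1-ol
Product: 28 1-{(2R,3R)-3-[2,4-bis(TIPSO)benzoyl]-4,6-bis(TIPSO)-2-[4-(TIPSO)phenyl]-2,3-dihydrobenzofuran-7-yl}-2-[4-(TIPSO)phenyl]prop-2-en-1-one
Conditions: Dess–Martin periodinane (3 equiv), NaHCO3, CH2Cl2, 0 °C → rt
Reagents that add atoms: none
Why: Dess–Martin oxidation of both secondary alcohols under buffered, non-basic conditions, the benzylic carbinol giving the C3 aryl ketone and the allylic/benzylic carbinol giving the α-aryl enone directly, so that no base-mediated α-methylenation is needed; C3 becomes α to a ketone, but trans is its thermodynamic configuration.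

Step 16
Reactants: 28 1-{(2R,3R)-3-[2,4-bis(TIPSO)benzoyl]-4,6-bis(TIPSO)-2-[4-(TIPSO)phenyl]-2,3-dihydrobenzofuran-7-yl}-2-[4-(TIPSO)phenyl]prop-2-en-1-one
Product: 29 1-[(2R,3R)-3-(2,4-dihydroxybenzoyl)-4,6-dihydroxy-2-(4-hydroxyphenyl)-2,3-dihydrobenzofuran-7-yl]-2-(4-hydroxyphenyl)prop-2-en-1-one (CNP0162111.1)
Conditions: HF·pyridine, pyridine/THF, 0 °C → rt
Reagents that add atoms: none
Why: Fluoride-mediated cleavage of the five aryl silyl ethers with buffered HF·pyridine, chosen over basic fluoride sources so that the liberated C6 hydroxyl should not add to the enone (oxa-Michael closure to an isoflavanone) and the acid-sensitive C2 benzylic ether is not ionised.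

**Compound list**

1 | phloroglucinol | Oc1cc(O)cc(O)c1 | starting material
2 | 3,5-bis(TIPSO)phenol | Oc1cc(O[Si](C(C)C)(C(C)C)C(C)C)cc(O[Si](C(C)C)(C(C)C)C(C)C)c1 | intermediate
3 | 4-hydroxybenzyl alcohol | OCc1ccc(O)cc1 | starting material
4 | sodium 4-(hydroxymethyl)phenoxide (formed in the flask, not isolated) | [Na+].[O-]c1ccc(CO)cc1 | intermediate
5 | 4-(TIPSO)benzyl alcohol | OCc1ccc(O[Si](C(C)C)(C(C)C)C(C)C)cc1 | intermediate
6 | 1-[4-(TIPSO)benzyloxy]-3,5-bis(TIPSO)benzene | CC(C)[Si](C(C)C)(C(C)C)Oc1ccc(COc2cc(O[Si](C(C)C)(C(C)C)C(C)C)cc(O[Si](C(C)C)(C(C)C)C(C)C)c2)cc1 | intermediate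
7 | 2-iodo-1-[4-(TIPSO)benzyloxy]-3,5-bis(TIPSO)benzene | CC(C)[Si](C(C)C)(C(C)C)Oc1ccc(COc2cc(O[Si](C(C)C)(C(C)C)C(C)C)cc(O[Si](C(C)C)(C(C)C)C(C)C)c2I)cc1 | intermediate
8 | ethyl diazoacetate | CCOC(=O)C=[N+]=[N-] | starting material
9 | ethyl 2-diazo-2-{2-[4-(TIPSO)benzyloxy]-4,6-bis(TIPSO)phenyl}acetate | CCOC(=O)C(=[N+]=[N-])c1c(OCc2ccc(O[Si](C(C)C)(C(C)C)C(C)C)cc2)cc(O[Si](C(C)C)(C(C)C)C(C)C)cc1O[Si](C(C)C)(C(C)C)C(C)C | intermediate
10 | ethyl (2R,3S)-4,6-bis(TIPSO)-2-[4-(TIPSO)phenyl]-2,3-dihydrobenzofuran-3-carboxylate, cis (formed in the flask, not isolated) | c1c(O[Si](C(C)C)(C(C)C)C(C)C)cc(O[Si](C(C)C)(C(C)C)C(C)C)c2c1O[C@@H](c1ccc(O[Si](C(C)C)(C(C)C)C(C)C)cc1)[C@H]2C(=O)OCC | intermediate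
11 | ethyl (2R,3R)-4,6-bis(TIPSO)-2-[4-(TIPSO)phenyl]-2,3-dihydrobenzofuran-3-carboxylate, trans | c1c(O[Si](C(C)C)(C(C)C)C(C)C)cc(O[Si](C(C)C)(C(C)C)C(C)C)c2c1O[C@@H](c1ccc(O[Si](C(C)C)(C(C)C)C(C)C)cc1)[C@@H]2C(=O)OCC | intermediate
12 | ethyl (2R,3R)-7-iodo-4,6-bis(TIPSO)-2-[4-(TIPSO)phenyl]-2,3-dihydrobenzofuran-3-carboxylate | Ic1c(O[Si](C(C)C)(C(C)C)C(C)C)cc(O[Si](C(C)C)(C(C)C)C(C)C)c2c1O[C@@H](c1ccc(O[Si](C(C)C)(C(C)C)C(C)C)cc1)[C@@H]2C(=O)OCC | intermediate
13 | diisobutylaluminium ethyl hemiacetal of aldehyde 14, hemiacetal carbon undefined (formed in the flask, not isolated) | Ic1c(O[Si](C(C)C)(C(C)C)C(C)C)cc(O[Si](C(C)C)(C(C)C)C(C)C)c2c1O[C@@H](c1ccc(O[Si](C(C)C)(C(C)C)C(C)C)cc1)[C@@H]2C(OCC)O[Al](CC(C)C)CC(C)C | intermediate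
14 | (2R,3R)-7-iodo-4,6-bis(TIPSO)-2-[4-(TIPSO)phenyl]-2,3-dihydrobenzofuran-3-carbaldehyde | Ic1c(O[Si](C(C)C)(C(C)C)C(C)C)cc(O[Si](C(C)C)(C(C)C)C(C)C)c2c1O[C@@H](c1ccc(O[Si](C(C)C)(C(C)C)C(C)C)cc1)[C@@H]2C=O | intermediate
15 | 4-bromoresorcinol | Oc1ccc(Br)c(O)c1 | starting material
16 | 1-bromo-2,4-bis(TIPSO)benzene | Brc1ccc(O[Si](C(C)C)(C(C)C)C(C)C)cc1O[Si](C(C)C)(C(C)C)C(C)C | intermediate
17 | [2,4-bis(TIPSO)phenyl]magnesium bromide (formed in the flask, not isolated) | Br[Mg]c1ccc(O[Si](C(C)C)(C(C)C)C(C)C)cc1O[Si](C(C)C)(C(C)C)C(C)C | intermediate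
18 | [2,4-bis(TIPSO)phenyl]{(2R,3S)-7-iodo-4,6-bis(TIPSO)-2-[4-(TIPSO)phenyl]-2,3-dihydrobenzofuran-3-yl}methanol, both carbinol epimers | Ic1c(O[Si](C(C)C)(C(C)C)C(C)C)cc(O[Si](C(C)C)(C(C)C)C(C)C)c2c1O[C@@H](c1ccc(O[Si](C(C)C)(C(C)C)C(C)C)cc1)[C@@H]2C(O)c1ccc(O[Si](C(C)C)(C(C)C)C(C)C)cc1O[Si](C(C)C)(C(C)C)C(C)C | intermediate
19 | chloromagnesium alkoxide of 18 carrying MgCl at C7 in place of iodine (formed in the flask, not isolated) | Cl[Mg]c1c(O[Si](C(C)C)(C(C)C)C(C)C)cc(O[Si](C(C)C)(C(C)C)C(C)C)c2c1O[C@@H](c1ccc(O[Si](C(C)C)(C(C)C)C(C)C)cc1)[C@@H]2C(O[Mg]Cl)c1ccc(O[Si](C(C)C)(C(C)C)C(C)C)cc1O[Si](C(C)C)(C(C)C)C(C)C | intermediate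
20 | chloromagnesium hemiaminal from 19 and DMF at C7 (formed in the flask, not isolated) | CN(C)C(O[Mg]Cl)c1c(O[Si](C(C)C)(C(C)C)C(C)C)cc(O[Si](C(C)C)(C(C)C)C(C)C)c2c1O[C@@H](c1ccc(O[Si](C(C)C)(C(C)C)C(C)C)cc1)[C@@H]2C(O[Mg]Cl)c1ccc(O[Si](C(C)C)(C(C)C)C(C)C)cc1O[Si](C(C)C)(C(C)C)C(C)C | intermediate
21 | (2R,3S)-3-{[2,4-bis(TIPSO)phenyl](hydroxy)methyl}-4,6-bis(TIPSO)-2-[4-(TIPSO)phenyl]-2,3-dihydrobenzofuran-7-carbaldehyde, both carbinol epimers | O=Cc1c(O[Si](C(C)C)(C(C)C)C(C)C)cc(O[Si](C(C)C)(C(C)C)C(C)C)c2c1O[C@@H](c1ccc(O[Si](C(C)C)(C(C)C)C(C)C)cc1)[C@@H]2C(O)c1ccc(O[Si](C(C)C)(C(C)C)C(C)C)cc1O[Si](C(C)C)(C(C)C)C(C)C | intermediate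
22 | 4'-hydroxyacetophenone | CC(=O)c1ccc(O)cc1 | starting material
23 | 4'-(TIPSO)acetophenone | CC(=O)c1ccc(O[Si](C(C)C)(C(C)C)C(C)C)cc1 | intermediate
24 | N'-{1-[4-(TIPSO)phenyl]ethylidene}-2,4,6-triisopropylbenzenesulfonohydrazide | CC(=NNS(=O)(=O)c1c(C(C)C)cc(C(C)C)cc1C(C)C)c1ccc(O[Si](C(C)C)(C(C)C)C(C)C)cc1 | intermediate
25 | N,C-dilithiated hydrazone from 24 (formed in the flask, not isolated) | [Li]CC(=NN([Li])S(=O)(=O)c1c(C(C)C)cc(C(C)C)cc1C(C)C)c1ccc(O[Si](C(C)C)(C(C)C)C(C)C)cc1 | intermediate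
26 | {1-[4-(TIPSO)phenyl]vinyl}lithium (formed in the flask, not isolated) | [Li]C(=C)c1ccc(O[Si](C(C)C)(C(C)C)C(C)C)cc1 | intermediate
27 | 1-{(2R,3S)-3-{[2,4-bis(TIPSO)phenyl](hydroxy)methyl}-4,6-bis(TIPSO)-2-[4-(TIPSO)phenyl]-2,3-dihydrobenzofuran-7-yl}-2-[4-(TIPSO)phenyl]prop-2-en-1-ol, mixture of carbinol epimers | C=C(C(O)c1c(O[Si](C(C)C)(C(C)C)C(C)C)cc(O[Si](C(C)C)(C(C)C)C(C)C)c2c1O[C@@H](c1ccc(O[Si](C(C)C)(C(C)C)C(C)C)cc1)[C@@H]2C(O)c1ccc(O[Si](C(C)C)(C(C)C)C(C)C)cc1O[Si](C(C)C)(C(C)C)C(C)C)c1ccc(O[Si](C(C)C)(C(C)C)C(C)C)cc1 | intermediate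
28 | 1-{(2R,3R)-3-[2,4-bis(TIPSO)benzoyl]-4,6-bis(TIPSO)-2-[4-(TIPSO)phenyl]-2,3-dihydrobenzofuran-7-yl}-2-[4-(TIPSO)phenyl]prop-2-en-1-one | C=C(C(=O)c1c(O[Si](C(C)C)(C(C)C)C(C)C)cc(O[Si](C(C)C)(C(C)C)C(C)C)c2c1O[C@@H](c1ccc(O[Si](C(C)C)(C(C)C)C(C)C)cc1)[C@@H]2C(=O)c1ccc(O[Si](C(C)C)(C(C)C)C(C)C)cc1O[Si](C(C)C)(C(C)C)C(C)C)c1ccc(O[Si](C(C)C)(C(C)C)C(C)C)cc1 | intermediate
29 | 1-[(2R,3R)-3-(2,4-dihydroxybenzoyl)-4,6-dihydroxy-2-(4-hydroxyphenyl)-2,3-dihydrobenzofuran-7-yl]-2-(4-hydroxyphenyl)prop-2-en-1-one (CNP0162111.1) | C=C(C(=O)c1c(O)cc(O)c2c1O[C@@H](c1ccc(O)cc1)[C@@H]2C(=O)c1ccc(O)cc1O)c1ccc(O)cc1 | target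

**Step count and risks**

Total: 16 steps. Longest linear sequence: 12 steps (1, 3, 4, 5, 6, 7, 8, 10, 11, 14, 15, 16).

Steps most likely to fail:

1. Step 5. Oxidative addition of zerovalent palladium into the doubly ortho-oxygenated, electron-rich iodide may be slow, so that dimerisation of ethyl diazoacetate or decomposition of the diazo product outruns the coupling. The fallback sets out from 7: a Negishi coupling with the Reformatsky reagent BrZnCH2CO2Et (Pd2(dba)3, XPhos, THF, 60 °C) should give ethyl 2-{2-[4-(TIPSO)benzyloxy]-4,6-bis(TIPSO)phenyl}acetate F1. Diazo transfer to F1 with 4-acetamidobenzenesulfonyl azide and DBU in MeCN then comes back to the route at 9.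

2. Step 6. The catalyst may discriminate poorly between the two enantiotopic benzylic hydrogens, because the carbenoid arene is substituted at both ortho positions. The fallback sets out from 9 and gives up catalyst control: achiral Rh2(OAc)4 in CH2Cl2 should give the racemic cis ester, that is 10 together with ethyl (2S,3R)-4,6-bis(TIPSO)-2-[4-(TIPSO)phenyl]-2,3-dihydrobenzofuran-3-carboxylate F2. DBU equilibrates this to the racemic trans ester, that is 11 together with ethyl (2S,3S)-4,6-bis(TIPSO)-2-[4-(TIPSO)phenyl]-2,3-dihydrobenzofuran-3-carboxylate F3. Preparative chromatography on a chiral stationary phase (cellulose tris(3,5-dimethylphenylcarbamate)) separates the enantiomers and comes back to the route at 11.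

3. Step 11. Iodine–magnesium exchange at the hindered, electron-rich C7 iodide may be incomplete, or the arylmagnesium may be protonated before it meets DMF, leaving the deiodinated arene. The fallback sets out from 18 and replaces the organomagnesium by cross-coupling: a Stille reaction with tributyl(vinyl)stannane (Pd(PPh3)4, toluene, 100 °C) should give [2,4-bis(TIPSO)phenyl]{(2R,3S)-4,6-bis(TIPSO)-2-[4-(TIPSO)phenyl]-7-vinyl-2,3-dihydrobenzofuran-3-yl}methanol F4. Lemieux–Johnson cleavage of the vinyl group of F4 (cat. OsO4, NaIO4, 2,6-lutidine, dioxane/H2O) comes back to the route at 21.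

**Further compounds**

F1 | step 5 | ethyl 2-{2-[4-(TIPSO)benzyloxy]-4,6-bis(TIPSO)phenyl}acetate | CCOC(=O)Cc1c(OCc2ccc(O[Si](C(C)C)(C(C)C)C(C)C)cc2)cc(O[Si](C(C)C)(C(C)C)C(C)C)cc1O[Si](C(C)C)(C(C)C)C(C)C
F2 | step 6 | ethyl (2S,3R)-4,6-bis(TIPSO)-2-[4-(TIPSO)phenyl]-2,3-dihydrobenzofuran-3-carboxylate (enantiomer of 10) | c1c(O[Si](C(C)C)(C(C)C)C(C)C)cc(O[Si](C(C)C)(C(C)C)C(C)C)c2c1O[C@H](c1ccc(O[Si](C(C)C)(C(C)C)C(C)C)cc1)[C@@H]2C(=O)OCC
F3 | step 6 | ethyl (2S,3S)-4,6-bis(TIPSO)-2-[4-(TIPSO)phenyl]-2,3-dihydrobenzofuran-3-carboxylate (enantiomer of 11) | c1c(O[Si](C(C)C)(C(C)C)C(C)C)cc(O[Si](C(C)C)(C(C)C)C(C)C)c2c1O[C@H](c1ccc(O[Si](C(C)C)(C(C)C)C(C)C)cc1)[C@H]2C(=O)OCC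
F4 | step 11 | [2,4-bis(TIPSO)phenyl]{(2R,3S)-4,6-bis(TIPSO)-2-[4-(TIPSO)phenyl]-7-vinyl-2,3-dihydrobenzofuran-3-yl}methanol | C=Cc1c(O[Si](C(C)C)(C(C)C)C(C)C)cc(O[Si](C(C)C)(C(C)C)C(C)C)c2c1O[C@@H](c1ccc(O[Si](C(C)C)(C(C)C)C(C)C)cc1)[C@@H]2C(O)c1ccc(O[Si](C(C)C)(C(C)C)C(C)C)cc1O[Si](C(C)C)(C(C)C)C(C)C
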